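**Retrosynthetic overview**
1. Feature: C19 (CH2OAc on C4) and C20 (CHO on C10) are syn-diaxial on ring A. They are tied back as a 19,20-δ-lactone, C20(=O)–O–C19, so ring A becomes the second three-atom bridge of a 2-oxabicyclo[3.3.1]nonane and C18 can come from a C4 methylidene.
2. Key cut C3–C4: iron-hydride hydrogen-atom transfer to C18, then 6-endo addition of the C4 radical to a propenoyl group on C10; the C1 ketone is removed afterwards.
3. Precursor: ring B is bought as a cyclohexenone ketal; C9–C11 by Johnson–Claisen, C20 by carbonylation, C4–C5 by conjugate addition of a 2-(silyloxymethyl)vinyl Grignard reagent, lactonisation, then aldol/oxidation at C10.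
4. Absolute configuration: one CBS reduction, relayed C5(O) → C9 → C5(C) → C10 → C4; C9 is equilibrated through the C8 ketone before C10 is made quaternary.
5. Ring order: ring B (purchased) → lactone ring → ring A (key step) → butenolide (C12 iodide alkylation, sulfoxide elimination); C8 methylidene by Wittig, C20 aldehyde by the last oxidation.

Key step: step 13

Remark: atoms carry labdane numbers (ring A = C1–C5, C10; ring B = C5–C10; C18/C19 on C4, C20 on C10, C11–C12 on C9); the target is read as the ent-labdane 19-acetoxy-20-oxo-8(17),13-dien-16,15-olide, with C19, C20 and C11 on one face and H5, H9 on the other.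
Assumption: 1,4-dioxaspiro[4.5]dec-6-en-8-one (1) is taken as a purchasable compound.

**Step 1**
Reactants: 1 1,4-dioxaspiro[4.5]dec-6-en-8-one
Product: 2 7-iodo-1,4-dioxaspiro[4.5]dec-6-en-8-one
Conditions: I2, pyridine, CH2Cl2, 0 °C → rt
Reagents that add atoms: iodine, II
Why: α-Iodination of a cyclic enone by pyridine-mediated conjugate addition, iodination and elimination (Baylis–Hillman-type pathway) is routine for 4,4-disubstituted cyclohexenones and does not touch the dioxolane.

**Step 2**
Reactants: 2 iodoenone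
Product: 3 (8R)-7-iodo-1,4-dioxaspiro[4.5]dec-6-en-8-ol
Conditions: (S)-2-methyl-CBS-oxazaborolidine (10 mol%), BH3·SMe2, THF, 0 °C; MeOH
Reagents that add atoms: none
Why: Corey–Bakshi–Shibata reduction, in which the iodo-substituted vinyl carbon acts as the large group, so the (S)-catalyst should give the (8R)-carbinol (this carbon is the future C5), the only external source of chirality in the route.

**Step 3**
Reactants: 3 iodo allylic alcohol
Product: 5 ethyl 2-[(6S)-7-iodo-1,4-dioxaspiro[4.5]dec-7-en-6-yl]acetate, via ketene acetal 4 (not isolated)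
Conditions: MeC(OEt)3, EtCO2H (cat.), xylene, 140 °C, EtOH distilled off
Reagents that add atoms: triethyl orthoacetate, CC(OCC)(OCC)OCC
Why: Johnson–Claisen rearrangement, whose [3,3] shift runs suprafacially across the cyclohexene, so the C5–O configuration is transferred to the new C9–C11 bond while the double bond moves to C10=C5 and the acetate unit becomes C11–C12.

**Step 4**
Reactants: 5 iodo ester
Product: 6 2-[(6S)-7-iodo-1,4-dioxaspiro[4.5]dec-7-en-6-yl]ethan-1-ol
Conditions: (i-Bu)2AlH, CH2Cl2, −78 → 0 °C
Reagents that add atoms: none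
Why: Hydride reduction of the ester to the primary alcohol; the alkenyl iodide and the dioxolane are inert to (i-Bu)2AlH at low temperature.

**Step 5**
Reactants: 6 iodo alcohol
Product: 7 2-[(6S)-7-iodo-1,4-dioxaspiro[4.5]dec-7-en-6-yl]ethyl 2,2-dimethylpropanoate
Conditions: PivCl, pyridine, DMAP (cat.), CH2Cl2, 0 °C
Reagents that add atoms: pivaloyl chloride, CC(C)(C)C(=O)Cl
Why: Acylation of a primary alcohol; the pivalate has no α-hydrogen, survives the organomagnesium, acid, amide-base and radical steps, and is removed for free in the LiAlH4 step.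

**Step 6**
Reactants: 7 iodo pivalate
Product: 8 methyl (6R)-6-[2-(2,2-dimethylpropanoyloxy)ethyl]-1,4-dioxaspiro[4.5]dec-7-ene-7-carboxylate
Conditions: PdCl2(PPh3)2 (5 mol%), CO (1 atm), Et3N, MeOH/DMF, 60 °C
Reagents that add atoms: carbon monoxide, [C-]#[O+]; methanol, CO
Why: Palladium-catalysed methoxycarbonylation of the alkenyl iodide (oxidative addition to zerovalent palladium, CO insertion, methanolysis) installs C20 as the C10 enoate without touching C9.

**Step 7**
Reactants: 9 2-bromoprop-2-en-1-ol
Product: 10 [(2-bromoprop-2-en-1-yl)oxy](tert-butyl)dimethylsilane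
Conditions: TBSCl, imidazole, CH2Cl2, rt
Reagents that add atoms: tert-butyldimethylsilyl chloride, C[Si](C)(Cl)C(C)(C)C
Why: Standard silylation of a primary allylic alcohol.

**Step 8**
Reactants: 8 enoate; 10 bromoallyl silyl ether
Product: 12 methyl (6R,8S)-8-{3-[(tert-butyldimethylsilyl)oxy]prop-1-en-2-yl}-6-[2-(2,2-dimethylpropanoyloxy)ethyl]-1,4-dioxaspiro[4.5]decane-7-carboxylate, via Grignard reagent 11 (not isolated)
Conditions: 10, Mg, BrCH2CH2Br (cat.), THF, 40 °C; then CuBr·SMe2 (10 mol%), Me3SiCl, 8, THF, −78 → −30 °C; aq. NH4Cl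
Reagents that add atoms: none
Why: Copper-catalysed, Me3SiCl-accelerated conjugate addition of an alkenyl Grignard reagent to an enoate; the C9 side chain stands pseudoaxial to avoid A(1,2) strain with the ester, so the alkenyl group should enter C5 on the opposite face (1,3-trans), which fixes C5, while C10 is protonated unselectively and is reset in step 11.

**Step 9**
Reactants: 12 conjugate adduct
Product: 14 keto lactone (19,20-lactone; C8 ketone; H5/H9 cis), via hydroxy keto ester 13 (not isolated)
Conditions: 2 M HCl, THF, 40 °C; then DBU (0.2 equiv), PhMe, 40 °C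
Reagents that add atoms: water, O
Why: Aqueous acid removes the allylic silyl ether and the dioxolane and closes the δ-lactone by intramolecular transesterification, and DBU then equilibrates C9 next to the C8 ketone to the equatorial epimer with H9 cis to H5 (thermodynamic control), which is the configuration of the target.

**Step 10**
Reactants: 14 keto lactone
Product: 15 C8 ethylene ketal of 14
Conditions: (Me3SiOCH2)2, Me3SiOTf (cat.), CH2Cl2, −78 → −20 °C
Reagents that add atoms: 1,2-bis(trimethylsilyloxy)ethane, C[Si](C)(C)OCCO[Si](C)(C)C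
Why: Silyl triflate-catalysed dioxolane formation from the bis(silyl ether) re-masks the C8 ketone, so that only the lactone α-hydrogen is acidic in step 11 and no alkene other than C4=C18 exists in step 13, without acid strong enough to move the exocyclic alkene.

**Step 11**
Reactants: 15 ketal lactone; 16 prop-2-enal
Product: 18 C10 aldol adduct of 15 (1-hydroxyprop-2-en-1-yl on C10), via lithium enolate 17 (not isolated)
Conditions: LiN(iPr)2, THF, −78 °C; 16, −78 °C; aq. NH4Cl at −78 °C
Reagents that add atoms: none
Why: Aldol addition of a lactone lithium enolate to acrolein (1,2-addition at −78 °C); the C9 side chain is pushed axial by A(1,3) strain with the enolate oxygen and, with C4 and C6 on C5, shields one face, so acrolein should add on the face of H5 and H9 and set the quaternary C10 with the lactone cis-fused to ring B.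

**Step 12**
Reactants: 18 aldol adduct
Product: 19 cis-fused 19,20-lactone with C4 methylidene, C10 prop-2-enoyl, C8 dioxolane and C9 2-(pivaloyloxy)ethyl
Conditions: Dess–Martin periodinane, CH2Cl2, 0 °C → rt
Reagents that add atoms: none
Why: Dess–Martin oxidation of the allylic alcohol to the vinyl ketone under non-basic conditions, which avoids retro-aldol cleavage at the quaternary C10.

**Step 13**
Reactants: 19 vinyl ketone lactone
Product: 20 8,8-(ethylenedioxy)-1-oxo-12-(pivaloyloxy)-13,14,15,16,17-pentanor-ent-labdan-20,19-olide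
Conditions: Fe(acac)3 (30 mol%), PhSiH3, EtOH/(CH2OH)2, 60 °C, 0.01 M
Reagents that add atoms: none
Why: The iron hydride formed from Fe(acac)3 and PhSiH3 transfers a hydrogen atom to C18 of the electron-rich 1,1-disubstituted alkene, the tertiary C4 radical inside the lactone ring adds to C3 (the β-carbon of the propenoyl group on C10), and the α-keto radical at C2 is reduced by divalent iron to the enolate and protonated by ethanol. The closest known reaction type is the iron-hydride hydrogen-atom-transfer reductive coupling of unactivated alkenes with enones (radical Giese addition), including its intramolecular use to build quaternary carbons. Ring A closes 6-endo-trig, both C2 and C3 ending in the ring, because the nucleophilic radical goes to the β-carbon and the 5-exo alternative would need attack at the α-carbon C2. The only new stereocentre, C4, is controlled by the lactone tether: C19 is already linked through oxygen to C20 on C10, so C3 can bond only so that C19 and C20 form the syn-diaxial bridge and C18 is equatorial, and the C10 configuration from step 11 makes the A/B fusion trans. The step needs hydrogen-atom transfer to C18 rather than to the electron-poor vinyl ketone and cyclisation before a second hydrogen-atom transfer; the electron-rich alkene is the faster acceptor, no other alkene is present (C8 is a dioxolane), and high dilution with the acceptor held axial on C10 favours ring closure.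

**Step 14**
Reactants: 20 C1 ketone
Product: 22 C1 enol triflate of 20, via potassium enolate 21 (not isolated)
Conditions: KN(SiMe3)2, THF, −78 °C; PhNTf2, −78 → 0 °C; aq. NH4Cl
Reagents that add atoms: N-phenylbis(trifluoromethanesulfonimide), O=S(=O)(N(c1ccccc1)S(=O)(=O)C(F)(F)F)C(F)(F)F
Why: Regiospecific enolisation (C2 is the only α-carbon with hydrogen, C10 being quaternary) and O-sulfonylation give the enol triflate; this route to deoxygenation is used because thioketalisation would also exchange the C8 dioxolane.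

**Step 15**
Reactants: 22 enol triflate
Product: 23 8,8-(ethylenedioxy)-12-(pivaloyloxy)-13,14,15,16,17-pentanor-ent-labd-1-en-20,19-olide
Conditions: Pd(OAc)2 (5 mol%), PPh3, HCO2H, Et3N, DMF, 60 °C
Reagents that add atoms: none
Why: Palladium-catalysed formate reduction of an enol triflate: oxidative addition to zerovalent palladium, formate exchange, decarboxylation and reductive elimination replace OTf by H.

**Step 16**
Reactants: 23 ring A alkene
Product: 24 8,8-(ethylenedioxy)-12-(pivaloyloxy)-13,14,15,16,17-pentanor-ent-labdan-20,19-olide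
Conditions: H2 (1 atm), 10% Pd/C, EtOAc, rt
Reagents that add atoms: none
Why: Heterogeneous catalytic hydrogenation of the only C=C bond in the molecule completes the removal of the C1 oxygen.

**Step 17**
Reactants: 24 ketal lactone
Product: 25 8-oxo-12-(pivaloyloxy)-13,14,15,16,17-pentanor-ent-labdan-20,19-olide
Conditions: 2 M HCl, THF, 40 °C
Reagents that add atoms: water, O
Why: Acid hydrolysis of the dioxolane; lactone and pivalate survive, and C9, again α to a ketone, keeps its equatorial side chain.

**Step 18**
Reactants: 25 C8 ketone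
Product: 26 12-(pivaloyloxy)-13,14,15,16-tetranor-ent-labd-8(17)-en-20,19-olide
Conditions: Ph3PCH3Br, KOtBu, THF, 0 → 50 °C
Reagents that add atoms: methyltriphenylphosphonium bromide, C[P+](c1ccccc1)(c1ccccc1)c1ccccc1.[Br-]
Why: Wittig methylenation of the C8 ketone, the standard entry to the 8(17)-exocyclic alkene of labdanes; the bridged neopentyl lactone and the pivalate are too hindered to compete.

**Step 19**
Reactants: 26 methylidene lactone
Product: 27 13,14,15,16-tetranor-ent-labd-8(17)-ene-12,19,20-triol
Conditions: LiAlH4, THF, 0 °C → rt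
Reagents that add atoms: none
Why: LiAlH4 reduces the lactone to the 19,20-diol and cleaves the pivalate in the same operation.

**Step 20**
Reactants: 27 triol
Product: 28 12-iodo-13,14,15,16-tetranor-ent-labd-8(17)-ene-19,20-diol
Conditions: I2 (1.05 equiv), PPh3, imidazole, CH2Cl2, 0 °C
Reagents that add atoms: iodine, II
Why: Appel-type iodination, in which only the unhindered C12 alcohol undergoes the SN2 displacement; the neopentyl alcohols at C19 and C20 are inert at 0 °C with one equivalent of reagent.

**Step 21**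
Reactants: 28 iodo diol
Product: 29 20-hydroxy-12-iodo-13,14,15,16-tetranor-ent-labd-8(17)-en-19-yl acetate
Conditions: AcCl (1.1 equiv), 2,4,6-collidine, CH2Cl2, −78 °C
Reagents that add atoms: acetyl chloride, CC(=O)Cl
Why: Kinetically controlled acylation: C19–OH sits on C4 beside a methyl group, whereas C20–OH sits on the ring-fusion carbon between C1, C5 and the substituted C9, so C19 should react first.

**Step 22**
Reactants: 29 mono-acetate
Product: 30 12-iodo-20-(triethylsilyloxy)-13,14,15,16-tetranor-ent-labd-8(17)-en-19-yl acetate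
Conditions: Et3SiOTf, 2,6-lutidine, CH2Cl2, −40 → 0 °C
Reagents that add atoms: triethylsilyl trifluoromethanesulfonate, CC[Si](CC)(CC)OS(=O)(=O)C(F)(F)F
Why: Silylation of the hindered neopentyl alcohol with the triflate reagent protects C20–OH from the enolate of step 24.

**Step 23**
Reactants: 31 3-bromooxolan-2-one
Product: 32 3-(phenylsulfanyl)oxolan-2-one
Conditions: PhSH, Et3N, CH2Cl2, 0 °C → rt
Reagents that add atoms: thiophenol, Sc1ccccc1
Why: SN2 displacement of an α-bromo lactone by thiolate.

**Step 24**
Reactants: 30 iodide; 32 phenylsulfanyl lactone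
Product: 34 19-acetoxy-13-(phenylsulfanyl)-20-(triethylsilyloxy)-ent-labd-8(17)-en-16,15-olide, via lithium enolate 33 (not isolated)
Conditions: 32, LiN(iPr)2, THF, −78 °C; then 30, HMPA, −78 → 0 °C
Reagents that add atoms: none
Why: Alkylation of a sulfur-stabilised lactone enolate with a primary iodide joins C12 to C13; the acetate is not deprotonated by this weakly basic enolate and the C13 configuration is irrelevant.

**Step 25**
Reactants: 34 sulfide
Product: 36 19-acetoxy-20-(triethylsilyloxy)-ent-labda-8(17),13-dien-16,15-olide, via sulfoxide 35 (not isolated)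
Conditions: mCPBA (1.0 equiv), CH2Cl2, −78 °C; then PhMe, 110 °C
Reagents that add atoms: none
Why: Sulfide oxidation is far faster than epoxidation of the exocyclic alkene at −78 °C, and thermal sulfoxide syn-elimination gives the endocyclic α-substituted butenolide.

**Step 26**
Reactants: 36 silyl ether
Product: 37 19-acetoxy-20-hydroxy-ent-labda-8(17),13-dien-16,15-olide
Conditions: HF·pyridine, THF, 0 °C → rt
Reagents that add atoms: none
Why: Fluoride cleavage of the silyl ether under mildly acidic conditions leaves acetate and butenolide intact.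

**Step 27**
Reactants: 37 C20 alcohol
Product: 38 19-acetoxy-20-oxo-ent-labda-8(17),13-dien-16,15-olide
Conditions: Dess–Martin periodinane, CH2Cl2, rt
Reagents that add atoms: none
Why: Dess–Martin oxidation of the neopentyl primary alcohol to the non-enolisable C20 aldehyde; acetate, exocyclic alkene and butenolide are inert.

**Compound list**
1 | 1,4-dioxaspiro[4.5]dec-6-en-8-one | O=C1C=CC2(OCCO2)CC1 | starting material
2 | 7-iodo-1,4-dioxaspiro[4.5]dec-6-en-8-one | O=C1C(I)=CC2(OCCO2)CC1 | intermediate
3 | (8R)-7-iodo-1,4-dioxaspiro[4.5]dec-6-en-8-ol | O[C@@H]1CCC2(OCCO2)C=C1I | intermediate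
4 | (8R)-8-[(1-ethoxyethenyl)oxy]-7-iodo-1,4-dioxaspiro[4.5]dec-6-ene (mixed ketene acetal) | C=C(OCC)O[C@@H]1CCC2(OCCO2)C=C1I | intermediate
5 | ethyl 2-[(6S)-7-iodo-1,4-dioxaspiro[4.5]dec-7-en-6-yl]acetate | CCOC(=O)C[C@@H]1C(I)=CCCC12OCCO2 | intermediate
6 | 2-[(6S)-7-iodo-1,4-dioxaspiro[4.5]dec-7-en-6-yl]ethan-1-ol | OCC[C@@H]1C(I)=CCCC12OCCO2 | intermediate
7 | 2-[(6S)-7-iodo-1,4-dioxaspiro[4.5]dec-7-en-6-yl]ethyl 2,2-dimethylpropanoate | CC(C)(C)C(=O)OCC[C@@H]1C(I)=CCCC12OCCO2 | intermediate
8 | methyl (6R)-6-[2-(2,2-dimethylpropanoyloxy)ethyl]-1,4-dioxaspiro[4.5]dec-7-ene-7-carboxylate | CC(C)(C)C(=O)OCC[C@@H]1C(C(=O)OC)=CCCC12OCCO2 | intermediate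
9 | 2-bromoprop-2-en-1-ol | OCC(Br)=C | starting material
10 | [(2-bromoprop-2-en-1-yl)oxy](tert-butyl)dimethylsilane | C=C(Br)CO[Si](C)(C)C(C)(C)C | intermediate
11 | {3-[(tert-butyldimethylsilyl)oxy]prop-1-en-2-yl}magnesium bromide | C=C([Mg]Br)CO[Si](C)(C)C(C)(C)C | intermediate
12 | methyl (6R,8S)-8-{3-[(tert-butyldimethylsilyl)oxy]prop-1-en-2-yl}-6-[2-(2,2-dimethylpropanoyloxy)ethyl]-1,4-dioxaspiro[4.5]decane-7-carboxylate; H5 and H9 trans; both C10 epimers | C=C(CO[Si](C)(C)C(C)(C)C)[C@H]1CCC2(OCCO2)[C@H](CCOC(=O)C(C)(C)C)C1C(=O)OC | intermediate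
13 | methyl 6-(3-hydroxyprop-1-en-2-yl)-2-[2-(2,2-dimethylpropanoyloxy)ethyl]-3-oxocyclohexane-1-carboxylate; configuration as in 12 | C=C(CO)[C@H]1CCC(=O)[C@H](CCOC(=O)C(C)(C)C)C1C(=O)OC | intermediate
14 | 2-[4-methylidene-1,7-dioxo-3,4,4a,5,6,7,8,8a-octahydro-1H-isochromen-8-yl]ethyl 2,2-dimethylpropanoate; 19,20-lactone with C8 ketone; H5 and H9 cis; both C10 epimers | C=C1COC(=O)C2[C@H](CCOC(=O)C(C)(C)C)C(=O)CC[C@H]12 | intermediate
15 | C8 ethylene ketal of 14 (spiro-dioxolane at the former ketone) | C=C1COC(=O)C2[C@H](CCOC(=O)C(C)(C)C)C3(OCCO3)CC[C@H]12 | intermediate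
16 | prop-2-enal (acrolein) | C=CC=O | starting material
17 | lithium enolate of 15 (C10=C20–OLi) | C=C1COC(O[Li])=C2[C@H](CCOC(=O)C(C)(C)C)C3(OCCO3)CC[C@H]12 | intermediate
18 | 15 carrying a 1-hydroxyprop-2-en-1-yl group on C10, on the face of H5 and H9; both carbinol epimers | C=C1COC(=O)[C@]2(C(O)C=C)[C@H](CCOC(=O)C(C)(C)C)C3(OCCO3)CC[C@H]12 | intermediate
19 | cis-fused 19,20-lactone with C4 methylidene, C10 prop-2-enoyl (cis to H5), C8 dioxolane and C9 2-(pivaloyloxy)ethyl (cis to the lactone carbonyl) | C=C1COC(=O)[C@]2(C(=O)C=C)[C@H](CCOC(=O)C(C)(C)C)C3(OCCO3)CC[C@H]12 | intermediate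
20 | 8,8-(ethylenedioxy)-1-oxo-12-(pivaloyloxy)-13,14,15,16,17-pentanor-ent-labdan-20,19-olide (lactone-bridged trans-decalin, C18 equatorial) | O=C1OC[C@]2(C)CCC(=O)[C@]13[C@H](CCOC(=O)C(C)(C)C)C4(OCCO4)CC[C@H]23 | intermediate
21 | potassium C1(2)-enolate of 20 | O=C1OC[C@]2(C)CC=C(O[K])[C@]13[C@H](CCOC(=O)C(C)(C)C)C4(OCCO4)CC[C@H]23 | intermediate
22 | 1-(trifluoromethanesulfonyloxy)-1-ene derived from 20 | O=C1OC[C@]2(C)CC=C(OS(=O)(=O)C(F)(F)F)[C@]13[C@H](CCOC(=O)C(C)(C)C)C4(OCCO4)CC[C@H]23 | intermediate
23 | 8,8-(ethylenedioxy)-12-(pivaloyloxy)-13,14,15,16,17-pentanor-ent-labd-1-en-20,19-olide | O=C1OC[C@]2(C)CC=C[C@]13[C@H](CCOC(=O)C(C)(C)C)C4(OCCO4)CC[C@H]23 | intermediate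
24 | 8,8-(ethylenedioxy)-12-(pivaloyloxy)-13,14,15,16,17-pentanor-ent-labdan-20,19-olide | O=C1OC[C@]2(C)CCC[C@]13[C@H](CCOC(=O)C(C)(C)C)C4(OCCO4)CC[C@H]23 | intermediate
25 | 8-oxo-12-(pivaloyloxy)-13,14,15,16,17-pentanor-ent-labdan-20,19-olide | O=C1OC[C@]2(C)CCC[C@]13[C@H](CCOC(=O)C(C)(C)C)C(=O)CC[C@H]23 | intermediate
26 | 12-(pivaloyloxy)-13,14,15,16-tetranor-ent-labd-8(17)-en-20,19-olide | O=C1OC[C@]2(C)CCC[C@]13[C@H](CCOC(=O)C(C)(C)C)C(=C)CC[C@H]23 | intermediate
27 | 13,14,15,16-tetranor-ent-labd-8(17)-ene-12,19,20-triol | C=C1CC[C@@H]2[C@](C)(CO)CCC[C@@]2(CO)[C@@H]1CCO | intermediate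
28 | 12-iodo-13,14,15,16-tetranor-ent-labd-8(17)-ene-19,20-diol | C=C1CC[C@@H]2[C@](C)(CO)CCC[C@@]2(CO)[C@@H]1CCI | intermediate
29 | 20-hydroxy-12-iodo-13,14,15,16-tetranor-ent-labd-8(17)-en-19-yl acetate | C=C1CC[C@@H]2[C@](C)(COC(C)=O)CCC[C@@]2(CO)[C@@H]1CCI | intermediate
30 | 12-iodo-20-(triethylsilyloxy)-13,14,15,16-tetranor-ent-labd-8(17)-en-19-yl acetate | C=C1CC[C@@H]2[C@](C)(COC(C)=O)CCC[C@@]2(CO[Si](CC)(CC)CC)[C@@H]1CCI | intermediate
31 | 3-bromooxolan-2-one (α-bromo-γ-butyrolactone) | O=C1OCCC1Br | starting material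
32 | 3-(phenylsulfanyl)oxolan-2-one (racemic) | O=C1OCCC1Sc1ccccc1 | intermediate
33 | lithium enolate of 32 | [Li]OC1=C(Sc2ccccc2)CCO1 | intermediate
34 | 19-acetoxy-13-(phenylsulfanyl)-20-(triethylsilyloxy)-ent-labd-8(17)-en-16,15-olide; both C13 epimers | C=C1CC[C@@H]2[C@](C)(COC(C)=O)CCC[C@@]2(CO[Si](CC)(CC)CC)[C@@H]1CCC1(Sc2ccccc2)CCOC1=O | intermediate
35 | sulfoxide of 34 | C=C1CC[C@@H]2[C@](C)(COC(C)=O)CCC[C@@]2(CO[Si](CC)(CC)CC)[C@@H]1CCC1(S(=O)c2ccccc2)CCOC1=O | intermediate
36 | 19-acetoxy-20-(triethylsilyloxy)-ent-labda-8(17),13-dien-16,15-olide | C=C1CC[C@@H]2[C@](C)(COC(C)=O)CCC[C@@]2(CO[Si](CC)(CC)CC)[C@@H]1CCC1=CCOC1=O | intermediate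
37 | 19-acetoxy-20-hydroxy-ent-labda-8(17),13-dien-16,15-olide | C=C1CC[C@@H]2[C@](C)(COC(C)=O)CCC[C@@]2(CO)[C@@H]1CCC1=CCOC1=O | intermediate
38 | 19-acetoxy-20-oxo-ent-labda-8(17),13-dien-16,15-olide (CNP0109410.1) | C=C1CC[C@@H]2[C@](C)(COC(C)=O)CCC[C@@]2(C=O)[C@@H]1CCC1=CCOC1=O | target

**Step count**
Total step count: 27. Longest linear sequence: 25 steps (1–6, 8–22, 24–27); steps 7 and 23 make the two coupling partners.

**Steps most likely to fail**

Step 13. The C4 radical may take a second hydrogen atom before it reaches C3, or the iron hydride and silane may consume the vinyl ketone, so that ring A does not close. The fallback sets out from 15 and replaces the radical ring closure by an intermolecular radical addition followed by a polar ring closure. Iron-hydride Giese addition of the C4 methylidene of 15 to methyl acrylate (Fe(acac)3, PhSiH3, EtOH/(CH2OH)2, 60 °C) gives the C4-methyl propanoate adduct F1, with the new chain expected anti to C6. Treatment with KN(SiMe3)2 in THF (−78 → 0 °C) then closes ring A by Dieckmann-type acylation of the lactone enolate at C10 by the ester (C1–C10 bond). This can happen only on the face of the tether, and it returns to the route at 20.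

Step 11. The aldol addition at the crowded tertiary C10 may revert on warming (retro-aldol), or the enolate may add to acrolein in the 1,4 sense. The fallback sets out from 15. The same lithium enolate 17 is C-acylated with 3-chloropropanoyl chloride (THF, −78 °C) to the β-chloro ketone F2, and Et3N (CH2Cl2, 0 °C) eliminates HCl. This returns to the route at 19 without a reversible bond formation and without the oxidation of step 12.

Step 8. Conjugate addition to the trisubstituted enoate next to the branched C9 may be slow, so that the Grignard reagent attacks an ester carbonyl or is simply quenched. The fallback sets out from 7 and uses a more electrophilic acceptor. Palladium-catalysed formylation of the alkenyl iodide (Pd(PPh3)4, CO, Bu3SnH, THF, 50 °C) gives the enal F3. Copper-catalysed addition of 11 (CuBr·SMe2, Me3SiCl, THF, −78 °C) gives the 5,9-trans aldehyde F4. Pinnick oxidation (NaClO2, NaH2PO4, 2-methylbut-2-ene, t-BuOH/H2O) gives the acid F5, which lactonises under the conditions of step 9 and returns to the route at 14.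

**Further compounds**
F1 | step 13 | methyl 3-(C4-methyl lactone)propanoate: 15 with C18 as methyl and a 2-(methoxycarbonyl)ethyl chain (C3–C1) on C4 | C[C@]1(CCC(=O)OC)COC(=O)C2[C@H](CCOC(=O)C(C)(C)C)C3(OCCO3)CC[C@H]12
F2 | step 11 | 15 carrying a 3-chloropropanoyl group on C10 (cis to H5) | C=C1COC(=O)[C@]2(C(=O)CCCl)[C@H](CCOC(=O)C(C)(C)C)C3(OCCO3)CC[C@H]12
F3 | step 8 | 2-[(6R)-7-formyl-1,4-dioxaspiro[4.5]dec-7-en-6-yl]ethyl 2,2-dimethylpropanoate | CC(C)(C)C(=O)OCC[C@@H]1C(C=O)=CCCC12OCCO2
F4 | step 8 | aldehyde analogue of 12 (CHO in place of CO2Me on C10) | C=C(CO[Si](C)(C)C(C)(C)C)[C@H]1CCC2(OCCO2)[C@H](CCOC(=O)C(C)(C)C)C1C=O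
F5 | step 8 | carboxylic acid analogue of 12 (CO2H in place of CO2Me on C10) | C=C(CO[Si](C)(C)C(C)(C)C)[C@H]1CCC2(OCCO2)[C@H](CCOC(=O)C(C)(C)C)C1C(=O)O
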